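The route rests on cutting the C6′–C7′ bond of the nine-membered ring D (primed caryophyllane numbering). The feature exploited is the stretch C8′(=CH2)–C7′H2–C6′H2–C5′H. C8′ can be carried as a ketone and C6′/C7′ as the alkene of an enone, although ring D itself holds no endocyclic alkene. One ring-closing metathesis then forms C6′=C7′ and closes ring D. Its precursor is the complete cyclohexene ring C, as a diester. It bears a vinyl group on ring-fusion C5′ and, trans to it on quaternary C4′, a two-carbon arm ending in the trans-cyclobutyl (ring E) vinyl ketone. Ring C comes from an Ireland–Claisen ring contraction. trans-Communic acid and (−)-β-caryophyllene deliver the other stereocentres.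

Key step: step 17

Assumption: trans-communic acid and (−)-β-caryophyllene are bought as the natural single enantiomers; the (1R,9S)-cyclobutane of the latter has the configuration drawn for ring E.

Numbering:
- Labdane numbers are used for the diterpene half and continue as C14 and C15 for the two further carbons of ring C.
- Primed caryophyllane numbers are used for the other half: C1′/C9′ cyclobutane CH, C2′/C3′ two-carbon arm, C4′ quaternary carbon, C5′ ring-fusion CH, C6′/C7′ CH2, C8′ methylene-bearing carbon.
- Rings: A/B decalin, C cyclohexene, D nine-membered ring, E cyclobutane.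

Design remarks:
- (a) Electrophilic oxidants attack the trisubstituted C12=C13 bond of the communate diene before its vinyl group. The enal is therefore reached by cleaving that bond and rebuilding it with a formyl ylide.
- (b) Ring E is taken from the chiral pool. Lewis-acid additions of propiolates to isobutylene favour ene products, would put the gem-dimethyl carbon next to the carboxyl-bearing carbon (wrong regiochemistry), and would give a racemate.
- (c) The vinyl ketone is carried as an N-methoxy-N-methylamide and released one step before the key step.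

**Fragment 1 (labdane lactone)**

Step 1
Reactants: 1 trans-communic acid
Product: 2 methyl trans-communate
Conditions: MeI, K2CO3, DMF, rt
Reagents that add atoms: iodomethane, CI
Why: Carboxylate O-alkylation (SN2 on MeI) avoids attack at the hindered axial C19 carbonyl, spares the acid-sensitive diene and touches no stereocentre.

Step 2
Reactants: 2 methyl trans-communate
Product: 4 methyl 12-oxo-13,14,15,16-tetranorlabd-8(17)-en-19-oate, via C12–C13 ozonide 3 (not isolated)
Conditions: O3 (1.0 equiv, standardized CH2Cl2 solution), CH2Cl2, −78 °C; then Me2S, −78 °C → rt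
Reagents that add atoms: ozone, [O-][O+]=O
Why: Chemoselective ozonolysis: one equivalent of ozone should be consumed by the most electron-rich alkene, the trisubstituted C12=C13 bond of the diene, ahead of the C8=C17 methylene that is screened by the side chain and the angular methyl group, and Me2S reduces the ozonide to the aldehyde.

Step 3
Reactants: 4 methyl 12-oxo-13,14,15,16-tetranorlabd-8(17)-en-19-oate; 5 2-(triphenylphosphoranylidene)propanal
Product: 6 methyl (12E)-14-oxo-15-norlabda-8(17),12-dien-19-oate (the E-enal)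
Conditions: 5 (1.2 equiv), toluene, 90 °C
Reagents that add atoms: none
Why: Wittig olefination with a stabilised formyl ylide should give the (E)-trisubstituted enal, and the ylide reacts only sluggishly with the less electrophilic enal product.

Step 4
Reactants: 6 E-enal
Product: 7 (14R)-homoallylic alcohol (14-allyl-14-hydroxy derivative of 6 with 12E retained)
Conditions: allylSnBu3, (R)-BINOL (20 mol %), Ti(OiPr)4 (10 mol %), 4 Å MS, CH2Cl2, −20 °C
Reagents that add atoms: allyltributylstannane, C=CC[Sn](CCCC)(CCCC)CCCC
Why: Keck asymmetric allylation: the (R)-BINOL–titanium Lewis acid shields one face of the α-methyl enal so that allyl transfer sets the (14R)-carbinol under catalyst control, the remote decalin centres exerting no bias.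

Step 5
Reactants: 7 (14R)-homoallylic alcohol; 8 acryloyl chloride
Product: 9 acrylate ester of 7
Conditions: 8, Et3N, DMAP (cat.), CH2Cl2, 0 °C
Reagents that add atoms: none
Why: DMAP-catalysed O-acylation of the secondary allylic alcohol proceeds with retention at C14.

Step 6
Reactants: 9 acrylate ester of 7
Product: 10 (6R)-6-alkenyl-5,6-dihydro-2H-pyran-2-one (alkenyl = (E)-1-methyl-2-(labdanylmethyl)vinyl)
Conditions: second-generation Grubbs catalyst (H2IMes)(PCy3)Cl2Ru=CHPh (5 mol %), CH2Cl2 (5 mM), 40 °C
Reagents that add atoms: none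
Why: Ring-closing metathesis: the catalyst enters at the terminal allyl alkene and closes the unstrained six-membered enoate, while the trisubstituted and the hindered 1,1-disubstituted alkenes stay out.

Step 7
Reactants: 10 (6R)-dihydropyranone
Product: 12 (4S,6R)-4-vinyl-6-alkenyltetrahydropyran-2-one (4,6-trans), via TMS ketene acetal 11 (not isolated)
Conditions: vinylMgBr, CuBr·SMe2 (15 mol %), TMSCl, THF, −78 °C; then aq. citric acid, 0 °C
Reagents that add atoms: vinylmagnesium bromide, C=C[Mg]Br; chlorotrimethylsilane, C[Si](C)(C)Cl (silyl group of 11 only)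
Why: Copper-catalysed, TMSCl-accelerated conjugate addition delivers the vinyl group axially to the half-chair enoate anti to the pseudo-equatorial C6 side chain, which sets pyranone C4 (= C5′) trans to C6 (= C14).

**Fragment 2 (cyclobutane)**

Step 8
Reactants: 13 (−)-β-caryophyllene
Product: 14 4-[(1S,2R)-3,3-dimethyl-2-(3-oxobutyl)cyclobutyl]-4-oxobutanal
Conditions: K2OsO4·2H2O (2 mol %), NaIO4, 2,6-lutidine, 1,4-dioxane/H2O, rt
Reagents that add atoms: sodium periodate (oxygen, relayed through OsO4), [Na+].[O-]I(=O)(=O)=O
Why: Lemieux–Johnson cleavage of both alkenes is run exhaustively so that no selectivity is needed, and the two cyclobutane stereocentres are kept, C9′ sitting in its favoured trans arrangement.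

Step 9
Reactants: 14 diketo aldehyde
Product: 15 2-[(1S,2R)-3,3-dimethyl-2-(3-oxobutyl)cyclobutyl]furan
Conditions: p-TsOH·H2O (5 mol %), 4 Å MS, toluene, 80 °C
Reagents that add atoms: none
Why: Paal–Knorr furan synthesis: only the 1,4-related ketone/aldehyde pair can cyclodehydrate, which singles out the C8′ ketone from the remote methyl ketone.

Step 10
Reactants: 15 furyl ketone
Product: 16 (1S,2R)-3,3-dimethyl-2-(3-oxobutyl)cyclobutane-1-carboxylic acid
Conditions: RuCl3·xH2O (5 mol %), NaIO4, EtOAc/MeCN/H2O, rt
Reagents that add atoms: sodium periodate (oxygen, relayed through RuO4), [Na+].[O-]I(=O)(=O)=O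
Why: Oxidative degradation of a 2-substituted furan with catalytic RuO4 (furan as carboxyl surrogate) keeps C8′ as the acid carbon and leaves the ketone and the cyclobutane alone.

Step 11
Reactants: 16 keto acid
Product: 18 (1S,2R)-N-methoxy-N,3,3-trimethyl-2-(3-oxobutyl)cyclobutane-1-carboxamide, via acyl imidazole 17 (not isolated)
Conditions: CDI, CH2Cl2, rt; then MeNH(OMe)·HCl, rt
Reagents that add atoms: 1,1′-carbonyldiimidazole, O=C(n1ccnc1)n1ccnc1 (imidazolyl group of 17 only); N,O-dimethylhydroxylamine hydrochloride, CNOC.Cl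
Why: Amide coupling through the acyl imidazole installs the N-methoxy-N-methylamide, a latent vinyl ketone whose α-proton is far less acidic than that of a lactone.

Step 12
Reactants: 18 keto amide
Product: 20 (1S,2R)-2-(2-hydroxyethyl)-N-methoxy-N,3,3-trimethylcyclobutane-1-carboxamide, via acetate 19 (not isolated)
Conditions: mCPBA, CF3CO2H, CH2Cl2, 0 °C → rt; aqueous wash; then K2CO3 (cat.), MeOH, rt
Reagents that add atoms: 3-chloroperbenzoic acid, OOC(=O)c1cccc(Cl)c1
Why: Baeyer–Villiger oxidation, in which the primary alkyl group migrates in preference to methyl so that the acetyl unit ends up as an acetate on C3′, followed by transesterification to free the primary alcohol.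

Step 13
Reactants: 20 hydroxy amide
Product: 21 (1S,2R)-2-(2-iodoethyl)-N-methoxy-N,3,3-trimethylcyclobutane-1-carboxamide
Conditions: I2, PPh3, imidazole, CH2Cl2, 0 °C
Reagents that add atoms: iodine, II
Why: Appel-type iodination (SN2 of iodide on the alkoxyphosphonium ion) of an unhindered primary alcohol touches no stereocentre.

**Union and endgame**

Step 14
Reactants: 12 (4S,6R)-vinyl lactone; 21 iodo amide
Product: 23 (3R,4R,6R)-3-[2-(cyclobutyl)ethyl]-4-vinyl-6-alkenyltetrahydropyran-2-one (3,4-trans and 4,6-trans), via lithium enolate 22 (not isolated)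
Conditions: LDA, THF, −78 °C; then 21, HMPA, −78 → −30 °C
Reagents that add atoms: lithium diisopropylamide, [Li+].CC(C)[N-]C(C)C (lithium of 22 only)
Why: SN2 alkylation of the pre-formed lactone lithium enolate by the primary iodide brings the arm in anti to the neighbouring vinyl group, a centre that is flattened again in step 15, and the amide α-proton is too weakly acidic to quench the enolate.

Step 15
Reactants: 23 alkylated lactone
Product: 26 ring C diester bearing the C5′ vinyl group and the cyclobutyl N-methoxy-N-methylamide arm, via TBS ketene acetal 24 (not isolated), via TBS ester 25 (not isolated)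
Conditions: TBSCl, LDA (internal quench), THF/HMPA, −78 → 0 °C; toluene, 110 °C; then CsF, MeI, DMF, rt
Reagents that add atoms: tert-butyldimethylsilyl chloride, CC(C)(C)[Si](C)(C)Cl (silyl group of 24 and 25 only); iodomethane, CI
Why: Ireland–Claisen rearrangement run as a lactone ring contraction: the ring-locked silyl ketene acetal can reach the (E)-C12=C13 alkene only through a boat-like transition state on the face that carries the breaking C14–O bond, so the C14 configuration is relayed suprafacially to C12 and to quaternary C4′ (carboxyl cis to the C5′ vinyl and to the C12 labdanylmethyl group, two-carbon arm trans to both), and fluoride-triggered methylation of the silyl ester completes the diester.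

Step 16
Reactants: 26 diester amide
Product: 28 cyclohexene diester with C5′ vinyl group and trans-cyclobutyl vinyl ketone arm (metathesis precursor), via magnesium hemiaminal 27 (not isolated)
Conditions: vinylMgBr, THF, 0 °C; inverse quench into cold 1 M HCl/Et2O
Reagents that add atoms: vinylmagnesium bromide, C=C[Mg]Br
Why: Weinreb ketone synthesis: the magnesium-chelated adduct holds until the acidic quench so that only one vinyl group is transferred, the acid keeps the released amine from adding to the enone, and the two esters on fully substituted carbons are too hindered to react.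

Step 17
Reactants: 28 metathesis precursor
Product: 29 pentacyclic (6′Z)-cyclononenone diester
Conditions: second-generation Hoveyda–Grubbs catalyst (H2IMes)Cl2Ru(=CH-2-iPrOC6H4) (2 × 7.5 mol %, slow addition), 1,4-benzoquinone (20 mol %), toluene (0.5 mM), 80 °C, Ar sparge
Reagents that add atoms: none
Why: Ring-closing olefin metathesis: the ruthenium alkylidene is taken up by the electron-neutral C5′ vinyl group, adds to the vinyl ketone through a metallacyclobutane and releases the C6′=C7′ alkene while ethylene is swept out. The closest known reaction type is ring-closing metathesis to nine-membered carbocycles, combined with the enone-forming closure of acryloyl-type partners by phosphine-free second-generation catalysts. Ring D closes as a nine-membered ring by union of the two terminal alkene carbons, and only the Z-alkene fits a ring of this size. No stereocentre is created, and the epimerisable C9′ stays in its more stable trans arrangement. Ring closure has to beat cross-metathesis oligomerisation, which is secured by high dilution, by the trans placement of the two arms on C4′/C5′ of ring C and by the trans-cyclobutane that freezes part of the tether. Site selectivity follows from substitution, since the trisubstituted C13=C14 and the hindered 1,1-disubstituted C8=C17 alkenes are poor substrates, and benzoquinone suppresses hydride-induced alkene migration.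

Step 18
Reactants: 29 Z-cyclononenone diester
Product: 30 pentacyclic cyclononanone diester
Conditions: [(Ph3P)CuH]6, degassed H2O, toluene, rt
Reagents that add atoms: none
Why: Copper hydride conjugate reduction: the soft hydride adds only to the enone β-carbon C6′, water protonates the copper enolate at once, and isolated alkenes and esters are inert.

Step 19
Reactants: 30 cyclononanone diester
Product: 31 dimethyl ester of the target
Conditions: Ph3PCH3Br (slight excess over base), KOtBu, THF, 0 → 40 °C
Reagents that add atoms: methyltriphenylphosphonium bromide, C[P+](c1ccccc1)(c1ccccc1)c1ccccc1.[Br-]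
Why: Wittig methylenation of the C8′ ketone, with no free alkoxide present so that enolate side reactions with the nearby C4′ ester are avoided and C9′ stays in its thermodynamically preferred trans ring fusion.

Step 20
Reactants: 31 dimethyl ester of the target
Product: 32 target diacid CNP0330729.1
Conditions: n-PrSLi (from n-PrSH, n-BuLi), HMPA, rt → 50 °C; then cold 1 M HCl to pH 3
Reagents that add atoms: none
Why: Nucleophilic ester dealkylation (SN2 of thiolate at the methyl carbons) bypasses both shielded carbonyl groups in one operation and is non-acidic, so the two exocyclic methylenes and the ring C alkene should not migrate.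

**Compound list**

1 | trans-communic acid | C=C/C(C)=C/C[C@H]1C(=C)CC[C@@H]2[C@]1(C)CCC[C@]2(C)C(=O)O | starting material
2 | methyl trans-communate | C=C/C(C)=C/C[C@H]1C(=C)CC[C@@H]2[C@]1(C)CCC[C@]2(C)C(=O)OC | intermediate
3 | C12–C13 secondary ozonide of 2 (mixture at the two acetal carbons) | C=CC1(C)OOC(C[C@H]2C(=C)CC[C@@H]3[C@]2(C)CCC[C@]3(C)C(=O)OC)O1 | intermediate
4 | methyl 12-oxo-13,14,15,16-tetranorlabd-8(17)-en-19-oate | O=CC[C@H]1C(=C)CC[C@@H]2[C@]1(C)CCC[C@]2(C)C(=O)OC | intermediate
5 | 2-(triphenylphosphoranylidene)propanal | CC(C=O)=P(c1ccccc1)(c1ccccc1)c1ccccc1 | starting material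
6 | methyl (12E)-14-oxo-15-norlabda-8(17),12-dien-19-oate | O=C/C(C)=C/C[C@H]1C(=C)CC[C@@H]2[C@]1(C)CCC[C@]2(C)C(=O)OC | intermediate
7 | (14R)-homoallylic alcohol | C=CC[C@@H](O)/C(C)=C/C[C@H]1C(=C)CC[C@@H]2[C@]1(C)CCC[C@]2(C)C(=O)OC | intermediate
8 | acryloyl chloride | C=CC(=O)Cl | starting material
9 | acrylate ester of 7 | C=CC[C@@H](OC(=O)C=C)/C(C)=C/C[C@H]1C(=C)CC[C@@H]2[C@]1(C)CCC[C@]2(C)C(=O)OC | intermediate
10 | (6R)-6-alkenyl-5,6-dihydro-2H-pyran-2-one | O=C1C=CC[C@@H](O1)/C(C)=C/C[C@H]2C(=C)CC[C@@H]3[C@]2(C)CCC[C@]3(C)C(=O)OC | intermediate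
11 | TMS ketene acetal of 12 | C[Si](C)(C)OC1=C[C@@H](C=C)C[C@@H](O1)/C(C)=C/C[C@H]2C(=C)CC[C@@H]3[C@]2(C)CCC[C@]3(C)C(=O)OC | intermediate
12 | (4S,6R)-4-vinyl-6-alkenyltetrahydropyran-2-one (4,6-trans) | O=C1C[C@@H](C=C)C[C@@H](O1)/C(C)=C/C[C@H]2C(=C)CC[C@@H]3[C@]2(C)CCC[C@]3(C)C(=O)OC | intermediate
13 | (−)-β-caryophyllene (1R,4E,9S) | C=C1CC/C=C(\C)CC[C@@H]2[C@@H]1CC2(C)C | starting material
14 | 4-[(1S,2R)-3,3-dimethyl-2-(3-oxobutyl)cyclobutyl]-4-oxobutanal | CC(=O)CC[C@@H]1[C@@H](C(=O)CCC=O)CC1(C)C | intermediate
15 | 2-[(1S,2R)-3,3-dimethyl-2-(3-oxobutyl)cyclobutyl]furan | CC(=O)CC[C@@H]1[C@@H](c2ccco2)CC1(C)C | intermediate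
16 | (1S,2R)-3,3-dimethyl-2-(3-oxobutyl)cyclobutane-1-carboxylic acid | CC(=O)CC[C@@H]1[C@@H](C(=O)O)CC1(C)C | intermediate
17 | acyl imidazole of 16 | CC(=O)CC[C@@H]1[C@@H](C(=O)n2ccnc2)CC1(C)C | intermediate
18 | (1S,2R)-N-methoxy-N,3,3-trimethyl-2-(3-oxobutyl)cyclobutane-1-carboxamide | CC(=O)CC[C@@H]1[C@@H](C(=O)N(C)OC)CC1(C)C | intermediate
19 | acetate of 20 | CC(=O)OCC[C@@H]1[C@@H](C(=O)N(C)OC)CC1(C)C | intermediate
20 | (1S,2R)-2-(2-hydroxyethyl)-N-methoxy-N,3,3-trimethylcyclobutane-1-carboxamide | OCC[C@@H]1[C@@H](C(=O)N(C)OC)CC1(C)C | intermediate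
21 | (1S,2R)-2-(2-iodoethyl)-N-methoxy-N,3,3-trimethylcyclobutane-1-carboxamide | ICC[C@@H]1[C@@H](C(=O)N(C)OC)CC1(C)C | intermediate
22 | lithium enolate of 12 | [Li+].[O-]C1=C[C@@H](C=C)C[C@@H](O1)/C(C)=C/C[C@H]2C(=C)CC[C@@H]3[C@]2(C)CCC[C@]3(C)C(=O)OC | intermediate
23 | (3R,4R,6R)-3-alkylated lactone (3,4-trans, 4,6-trans) | O=C1[C@H](CC[C@@H]2[C@@H](C(=O)N(C)OC)CC2(C)C)[C@@H](C=C)C[C@@H](O1)/C(C)=C/C[C@H]3C(=C)CC[C@@H]4[C@]3(C)CCC[C@]4(C)C(=O)OC | intermediate
24 | TBS ketene acetal of 23 | CC(C)(C)[Si](C)(C)OC1=C(CC[C@@H]2[C@@H](C(=O)N(C)OC)CC2(C)C)[C@@H](C=C)C[C@@H](O1)/C(C)=C/C[C@H]3C(=C)CC[C@@H]4[C@]3(C)CCC[C@]4(C)C(=O)OC | intermediate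
25 | ring C TBS ester (rearranged) | C=C[C@H]2CC=C(C)[C@@H](C[C@H]3C(=C)CC[C@@H]4[C@]3(C)CCC[C@]4(C)C(=O)OC)[C@]2(C(=O)O[Si](C)(C)C(C)(C)C)CC[C@@H]2[C@@H](C(=O)N(C)OC)CC2(C)C | intermediate
26 | ring C diester with cyclobutyl N-methoxy-N-methylamide arm | C=C[C@H]2CC=C(C)[C@@H](C[C@H]3C(=C)CC[C@@H]4[C@]3(C)CCC[C@]4(C)C(=O)OC)[C@]2(C(=O)OC)CC[C@@H]2[C@@H](C(=O)N(C)OC)CC2(C)C | intermediate
27 | magnesium hemiaminal from 26 (new carbon unassigned) | C=C[C@H]2CC=C(C)[C@@H](C[C@H]3C(=C)CC[C@@H]4[C@]3(C)CCC[C@]4(C)C(=O)OC)[C@]2(C(=O)OC)CC[C@@H]2[C@@H](C(C=C)(O[Mg]Br)N(C)OC)CC2(C)C | intermediate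
28 | cyclohexene diester with C5′ vinyl and cyclobutyl vinyl ketone arms | C=C[C@H]2CC=C(C)[C@@H](C[C@H]3C(=C)CC[C@@H]4[C@]3(C)CCC[C@]4(C)C(=O)OC)[C@]2(C(=O)OC)CC[C@@H]2[C@@H](C(=O)C=C)CC2(C)C | intermediate
29 | pentacyclic (6′Z)-cyclononenone diester | O=C1/C=C\[C@H]2CC=C(C)[C@@H](C[C@H]3C(=C)CC[C@@H]4[C@]3(C)CCC[C@]4(C)C(=O)OC)[C@]2(C(=O)OC)CC[C@@H]2[C@@H]1CC2(C)C | intermediate
30 | pentacyclic cyclononanone diester | O=C1CC[C@H]2CC=C(C)[C@@H](C[C@H]3C(=C)CC[C@@H]4[C@]3(C)CCC[C@]4(C)C(=O)OC)[C@]2(C(=O)OC)CC[C@@H]2[C@@H]1CC2(C)C | intermediate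
31 | dimethyl ester of the target | C=C1CC[C@H]2CC=C(C)[C@@H](C[C@H]3C(=C)CC[C@@H]4[C@]3(C)CCC[C@]4(C)C(=O)OC)[C@]2(C(=O)OC)CC[C@@H]2[C@@H]1CC2(C)C | intermediate
32 | CNP0330729.1 (diacid) | C=C1CC[C@H]2CC=C(C)[C@@H](C[C@H]3C(=C)CC[C@@H]4[C@]3(C)CCC[C@]4(C)C(=O)O)[C@]2(C(=O)O)CC[C@@H]2[C@@H]1CC2(C)C | target

Total step count: 20.
Longest linear sequence: 14 steps (1–7, then 14–20). The cyclobutane branch (steps 8–13, six steps) joins at step 14.

**Steps most likely to fail**

1. Step 17.
   - What may go wrong: intermolecular cross-metathesis may outrun closure of the medium ring. Initiation at the vinyl group next to the quaternary centre may be slow. The enone carbonyl may tie up the catalyst by chelation.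
   - Fallback: it sets out from 28 and returns at 29. The electron-poor partner is exchanged for an allylic alcohol, so that oxidation follows ring closure instead of preceding it. Luche reduction of 28 (NaBH4, CeCl3·7H2O, MeOH) gives the allylic alcohol F1, and both carbinol epimers serve. Its alkene is a more willing metathesis partner and profits from hydroxyl assistance. Ring-closing metathesis at high dilution gives the Z-cyclononenol F2. Dess–Martin periodinane oxidises F2 to 29.

2. Step 15.
   - What may go wrong: enolisation and O-silylation of the α-branched lactone may be incomplete. The boat-like transition state is crowded by the contact between the C13 methyl and the silyloxy group and by the emerging quaternary centre, so decay of the ketene acetal may outrun the rearrangement.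
   - Fallback: it sets out from 12, replaces steps 14 and 15, and returns at 26. The order of the two C–C bond formations is inverted. Lactone 12 is silylated to the less substituted TBS ketene acetal F3. F3 rearranges on heating to the TBS ester F4, and CsF/MeI turns this into the methyl ester F5, which still bears H on C4′. LDA/HMPA gives the lithium ester enolate F6. Iodide 21 should alkylate F6 on the face opposite to the two flanking cis substituents (C5′ vinyl and C12 labdanylmethyl), which is the configuration of 26.

3. Step 14.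
   - What may go wrong: slow substitution on the unactivated iodide may leave the lactone enolate time for proton transfer, self-condensation or a premature sigmatropic shift.
   - Fallback: it sets out from 18 and 7 and returns at 23. The arm is brought in with the acyl unit instead of by alkylation. KHMDS at −78 °C deprotonates the methyl group of 18 to the potassium enolate F7, and PhNTf2 traps it as the terminal enol triflate F8. Pd(OAc)2/PPh3-catalysed hydroxycarbonylation (CO, KOAc, DMF) gives the 2-substituted acrylic acid F9. Carbodiimide/DMAP esterification with 7 gives the diene ester F10. Ring-closing metathesis with the second-generation Grubbs catalyst gives the 3-substituted dihydropyranone F11. BF3·OEt2-assisted vinylcuprate addition anti to the C6 side chain, followed by equilibration of the α-centre with DBU, delivers 23.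

**Further compounds**

F1 | step 17 | allylic alcohol from 28 (carbinol epimers) | C=C[C@H]2CC=C(C)[C@@H](C[C@H]3C(=C)CC[C@@H]4[C@]3(C)CCC[C@]4(C)C(=O)OC)[C@]2(C(=O)OC)CC[C@@H]2[C@@H](C(O)C=C)CC2(C)C
F2 | step 17 | Z-cyclononenol (carbinol epimers) | OC1/C=C\[C@H]2CC=C(C)[C@@H](C[C@H]3C(=C)CC[C@@H]4[C@]3(C)CCC[C@]4(C)C(=O)OC)[C@]2(C(=O)OC)CC[C@@H]2[C@@H]1CC2(C)C
F3 | step 15 | TBS ketene acetal of 12 | CC(C)(C)[Si](C)(C)OC1=C[C@@H](C=C)C[C@@H](O1)/C(C)=C/C[C@H]2C(=C)CC[C@@H]3[C@]2(C)CCC[C@]3(C)C(=O)OC
F4 | step 15 | ring C TBS ester with H on C4′ | C=C[C@H]1CC=C(C)[C@@H](C[C@H]2C(=C)CC[C@@H]3[C@]2(C)CCC[C@]3(C)C(=O)OC)[C@H]1C(=O)O[Si](C)(C)C(C)(C)C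
F5 | step 15 | ring C methyl ester with H on C4′ | C=C[C@H]1CC=C(C)[C@@H](C[C@H]2C(=C)CC[C@@H]3[C@]2(C)CCC[C@]3(C)C(=O)OC)[C@H]1C(=O)OC
F6 | step 15 | lithium enolate of F5 | C=C[C@H]1CC=C(C)[C@@H](C[C@H]2C(=C)CC[C@@H]3[C@]2(C)CCC[C@]3(C)C(=O)OC)C1=C([O-])OC.[Li+]
F7 | step 14 | terminal potassium enolate of 18 | [K+].[O-]C(=C)CC[C@@H]1[C@@H](C(=O)N(C)OC)CC1(C)C
F8 | step 14 | terminal enol triflate of 18 | C=C(OS(=O)(=O)C(F)(F)F)CC[C@@H]1[C@@H](C(=O)N(C)OC)CC1(C)C
F9 | step 14 | 2-substituted acrylic acid | C=C(C(=O)O)CC[C@@H]1[C@@H](C(=O)N(C)OC)CC1(C)C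
F10 | step 14 | ester of F9 with 7 | C=CC[C@@H](OC(=O)C(=C)CC[C@@H]1[C@@H](C(=O)N(C)OC)CC1(C)C)/C(C)=C/C[C@H]2C(=C)CC[C@@H]3[C@]2(C)CCC[C@]3(C)C(=O)OC
F11 | step 14 | (6R)-3-substituted 5,6-dihydropyran-2-one | O=C1C(CC[C@@H]2[C@@H](C(=O)N(C)OC)CC2(C)C)=CC[C@@H](O1)/C(C)=C/C[C@H]3C(=C)CC[C@@H]4[C@]3(C)CCC[C@]4(C)C(=O)OC
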